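## Structural features

The target is one cyclohexane ring, neither fused nor bridged, with a quaternary carbinol carbon C1 bearing an exocyclic CH2OBz group (C7), a CHOH at C2 next to the methylene pair C3/C4, a CHOBz at C5 and a CHOH at C6 between C5 and C1. The four oxygenated ring carbons C2–C1–C6–C5 are contiguous stereocentres with the configuration 1S,2R,5R,6S in this numbering. The C1 hydroxyl is anti to the hydroxyls on both neighbours, the C5 benzoate is anti to the C6 hydroxyl, and C7 is therefore cis to the oxygens on C2 and C6. The fragile elements are the two esters among free hydroxyls, which can migrate under acid or base (C7 to C2 or C6 through six-membered and C5 to C6 through five-membered ortho-acid intermediates), and, on the way, any oxirane at the tertiary C1. The real difficulty is twofold: the absolute configuration of the quaternary C1, and placing exactly two acyl groups on a pentaol whose three secondary hydroxyls differ only slightly. The oxygens on C7, C1 and C2, with C1–O and C2–O anti, are the imprint of a 2,3-epoxy alcohol opened at C2, so the C7–C1=C2 allylic alcohol is the substrate for a reagent-controlled epoxidation; this is the feature the key step exploits. The anti C5–O/C6–O pair is likewise an oxirane opened at C5, which lets the C5 benzoate enter as the nucleophile.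

## Logic of the disconnections

13 to 12. Cut: the O–CH2Ph bond on the C2 oxygen. The C2 hydroxyl sits 1,3 to the C7 benzoate, so it stays masked as an ether until nothing else remains to be done. No skeletal simplification results, but acyl migration is kept out of every earlier step. The forward step must cleave a hindered secondary benzyl ether under neutral conditions without touching two benzoates.

12 to 10 and 11. Cut: the C5–O bond. The anti C5–O/C6–O pair is read as a C5–C6 oxirane opened at C5 by benzoate, so the ester arrives with its own oxygen and no secondary hydroxyl has to be distinguished by acylation. One stereocentre and one ester are removed. The forward step must attack C5 and not C6, with inversion, in a buffered medium that leaves the C7 ester and the tertiary hydroxyl alone.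

10 to 9. Cut: the acyl–O bond at C7. In 9 the primary C7 hydroxyl is the only acylable hydroxyl (the other is tertiary), so the position of this ester is not in question. The only demand is that the oxirane survives.

9 to 8. Cut: the C2–O bond. The anti C1–O/C2–O diol is the C1–C2 oxirane opened at C2, the carbon remote from the C7 carbinol. This leaves a bis-epoxide whose four stereocentres all sit in two three-membered rings. The forward step must deliver the nucleophile to C2 only, with inversion, and leave the second oxirane closed.

8 to 7. Cut: the C5–O and C6–O bonds of the second oxirane. They come from the C5=C6 alkene on the face of C7, anti to the first oxirane, which is the face the later C5 opening requires. Forming this oxirane before any ring-opening also removes the allylic character of the labile C1–O bond. Two stereocentres disappear. The forward step needs face control by the C7 hydroxyl and conditions mild enough for a tertiary allylic oxirane.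

7 to 5. Cut: the C1–O and C2–O bonds of the first oxirane (key step). All remaining stereochemistry is removed and an achiral dienol is reached; the C7 hydroxyl, native to the target, is the handle and 6 is the source of chirality. The forward step must choose one enantioface of C1=C2 under reagent control and prefer the allylic over the homoallylic alkene.

5 to 4. Change of oxidation level at C7 (two C7–H bonds in place of C7=O and C7–OMe). The ester is the form in which C7 can be attached by carbonylation. The reduction must be 1,2 and must not isomerise or aromatise the diene.

4 to 3. Cut: the C1–C7 bond. A vinylic C–O electrophile at C1 takes up CO and methanol under palladium catalysis, removing the only carbon outside the ring. The coupling has to run cold because substrate and product are reactive 1,3-dienes.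

3 to 1 (through 2). Cut: the O–S bond and, behind it, the α′ C–H bond of the enone (C2 in route numbering). Kinetic enolisation on the α′ side creates C1=C2 next to the existing C5=C6 and turns the carbonyl oxygen into a leaving group. The demand is regiocontrol of deprotonation (α′, not γ).

## Other disconnections considered

Alternative 1: The cut is the ring bond C1–C2. The forward key step would be an Ireland–Claisen rearrangement run as a ring contraction. In a six-membered lactone (C7 as carbonyl, ring oxygen on C4), the O-silylated enolate C7=C1 and an (E)-2-benzyloxyvinyl group on C4 would undergo the [3,3] shift, forming C1–C2, breaking O–C4 and leaving the cyclohexenecarboxylic acid A1.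
- In its favour: the carbocycle, the quaternary C1 and C2 arise in one stereospecific pericyclic event, and C5 and C6 come from the carbohydrate pool, so no catalyst-controlled step is needed. Every oxygen is individually protected, the C5 oxygen alone as a 4-methoxybenzyl ether, so the C5 and C7 benzoates could be placed without any regiochemical question. On this point it is better than the chosen plan, where the C5 ester depends on the regiochemistry of an oxirane opening.
- Against it here: the enolate of an α,β-dialkoxy lactone can expel the C6 alkoxide. The ring-contracting shift must pass through a boat-like transition state whose sense fixes both C1 and C2 and is hard to predict for a fully oxygenated ring. The stereodefined enol ether has to be built first. Afterwards the carboxyl must be reduced to C7, the 4-methoxybenzyl group exchanged for benzoate, and the alkene and three benzyl ethers removed by hydrogenation.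
- Comparison: on structure it builds the ring, whereas the chosen plan buys it. On mechanism both rest on stereospecific steps, the Claisen transferring chirality and the epoxidation importing it from a ligand. On step economy the sugar route is clearly longer, since the lactone alone would need about as many steps as the whole chosen route.

Alternative 2: The cuts are C2–C3 and C5–C6. The forward key step would be an amine-catalysed [3+3] annulation. The enamine of 2,2-dimethyl-1,3-dioxan-5-one A2 with a chiral secondary amine adds to acrolein A3 (C2–C3), and the enamine re-formed on the other α-carbon closes by aldol addition onto the new aldehyde (C5–C6) to give the bicyclic ketone A4.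
- In its favour: two achiral three-carbon pieces give the whole ring with the C2, C5 and C6 oxygens in place and three stereocentres in one operation, which is better step economy to the core than the chosen plan. The cis C2/C6 oxygens are tied in the acetonide and C5–OH is the only free hydroxyl, so the C5 benzoate is placed without competition; here too it is the better plan.
- Against it here: the quaternary C1 is still missing. C7 and the C1 hydroxyl would have to be added to the bridging ketone (methylenation, then dihydroxylation from the face away from the acetonide) with a facial bias that is only inferred. The β-hydroxy ketone can undergo retro-aldol reaction or dehydration, A3 polymerises readily, and both enantio- and diastereocontrol rest on the catalyst alone.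
- Comparison: structurally it constructs the ring and three of four stereocentres at once; the chosen plan sets only two in its key step, but these include the quaternary one. Mechanistically both are reagent-controlled, one by an enamine catalyst, the other by the titanium–tartrate template. In step count it is about equal or slightly shorter if every selectivity holds.

Alternative 3: The cut is C1–C6. The forward key step would be an intramolecular Morita–Baylis–Hillman reaction of the keto aldehyde A5. A trialkylphosphine adds to the vinyl ketone, the resulting enolate carbon C1 attacks the C6 aldehyde, and loss of the phosphine gives the 2-methylene-3-hydroxycyclohexanone A6 with C5 and C6 trans.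
- In its favour: the C5 benzoate is present from the start, so its position is never in question (better than the chosen plan on this point). The exocyclic methylene is exactly C7 and, flanked by the C2 and C6 oxygens, should be dihydroxylated anti to both, which is the face the C1 hydroxyl needs. The step count is comparable (equal).
- Against it here: the new C6 centre is set only by 1,2-induction from C5 in a reversible aldol step. The α-acyloxy aldehyde can epimerise under the nucleophilic catalyst. The trans hydroxy ester in A6 invites benzoyl migration and β-elimination towards a phenol. The (R) centre at C5 corresponds to the unnatural series of the amino-acid pool or needs an inversion. The C2 ketone must then be reduced to the hydroxyl cis to C6–OH.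
- Comparison: structurally it builds the ring and takes absolute configuration from the chiral pool rather than a catalyst. Mechanistically three of four stereocentres are substrate-controlled and each is a separate risk, whereas in the chosen plan all four follow from one ligand-controlled epoxidation through stereospecific steps. Step economy is about equal.

Key step: step 4

Remark on the chemistry (assumption 1): the oxirane needed in step 4 is (1S,2S), the sense induced by the natural L-(+)-tartrate ester, which gives (2S,3S) epoxy alcohols from (E)-allylic alcohols and the (1S,2S) epoxide from cyclohex-1-enylmethanol. Diethyl (2R,3R)-tartrate is therefore the ligand; the D-(−) ester would give the enantiomer.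

Remark on the chemistry (assumption 2): the oxirane of 7 is tertiary and allylic at C1, so the C5=C6 alkene is epoxidised before any nucleophile is brought to the C1–C2 oxirane, and the C5 benzoate is introduced by opening that second oxirane.

## Route

Step 1
Reactants: 1 cyclohex-2-en-1-one
Product: 3 cyclohexa-1,5-dien-1-yl trifluoromethanesulfonate, via lithium cyclohexa-1,5-dien-1-olate 2 (not isolated)
Conditions: LiN(i-Pr)2, THF, −78 °C; then PhNTf2, −78 °C → rt
Reagents that add atoms: N-phenylbis(trifluoromethanesulfonimide), O=S(=O)(N(c1ccccc1)S(=O)(=O)C(F)(F)F)C(F)(F)F
Why: LiN(i-Pr)2 removes the kinetically accessible α′ proton of the enone at −78 °C to give the cross-conjugated dienolate 2, which is O-sulfonylated by PhNTf2 (enol triflate formation); no stereocentre is formed.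

Step 2
Reactants: 3 cyclohexa-1,5-dien-1-yl trifluoromethanesulfonate
Product: 4 methyl cyclohexa-1,5-diene-1-carboxylate
Conditions: Pd(PPh3)4 (5 mol %), CO (1 atm), MeOH, Et3N, DMF, rt
Reagents that add atoms: carbon monoxide, [C-]#[O+]; methanol, CO
Why: Oxidative addition of zerovalent palladium into the vinylic C–OTf bond, CO insertion and methanolysis of the acylpalladium (alkoxycarbonylation of an enol triflate) form the C1–C7 bond; room temperature spares the diene from cycloaddition and isomerisation.

Step 3
Reactants: 4 methyl cyclohexa-1,5-diene-1-carboxylate
Product: 5 (cyclohexa-1,5-dien-1-yl)methanol
Conditions: i-Bu2AlH (2.5 equiv), CH2Cl2, −78 → 0 °C; aq. KNaC4H4O6 work-up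
Reagents that add atoms: none
Why: Two hydride transfers from i-Bu2AlH reduce the conjugated ester in the 1,2 sense to the primary allylic alcohol (ester-to-alcohol reduction) without touching the diene; the non-acidic tartrate work-up protects the easily aromatised cyclohexadiene.

Step 4
Reactants: 5 (cyclohexa-1,5-dien-1-yl)methanol; 6 diethyl L-(+)-tartrate (ligand, 12 mol %, not incorporated)
Product: 7 [(1S,2S)-1,2-epoxycyclohex-5-en-1-yl]methanol
Conditions: Ti(OiPr)4 (10 mol %), 6 (12 mol %), t-BuOOH (1.5 equiv, anhydrous), 4 Å sieves, CH2Cl2, −25 °C; cold aq. NaOH/NaCl work-up
Reagents that add atoms: tert-butyl hydroperoxide, CC(C)(C)OO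
Why: Katsuki–Sharpless asymmetric epoxidation: C7–OH and t-BuOOH exchange onto the dimeric [Ti(tartrate)(OiPr)2]2 catalyst, and the bound peroxide oxygen passes in one concerted step to the C1=C2 alkene held by the C7 alkoxide, closing the oxirane by syn transfer of a single oxygen atom to both carbons (an atom transfer, not a nucleophilic cyclisation), so C1–O and C2–O form together and the ring fusion is necessarily cis. The closest known cases are cyclohex-1-enylmethanol, other (E)-2,3-disubstituted allylic alcohols and conjugated dienols, all good substrates for this catalyst. Both new stereocentres, C1 and C2, are set by the reagent: the L-(+)-tartrate ligand adds oxygen to the face that gives (2S,3S) epoxy alcohols from (E)-allylic alcohols and the (1S,2S) epoxide from cyclohex-1-enylmethanol, and the vinylic C6 here only takes the place of a ring methylene, so the (1S,2S) oxirane with oxygen on the face that the C1 hydroxyl occupies in 13 is expected. The step needs site selectivity between two alkenes: only the allylic C1=C2 bond can reach the peroxide within the template formed by the C7 alkoxide, it is also the more substituted and electron-rich alkene, and the homoallylic C5=C6 bond reacts far more slowly under these conditions. It also needs the tertiary allylic oxirane to survive, hence the catalytic, sieve-dried, low-temperature variant and a non-acidic work-up.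

Step 5
Reactants: 7 [(1S,2S)-1,2-epoxycyclohex-5-en-1-yl]methanol
Product: 8 [(1S,2S,5S,6S)-1,2:5,6-diepoxycyclohexyl]methanol (oxiranes on opposite faces; C5–C6 oxirane on the face of C7)
Conditions: VO(acac)2 (3 mol %), t-BuOOH (1.3 equiv), CH2Cl2, 0 °C → rt
Reagents that add atoms: tert-butyl hydroperoxide, CC(C)(C)OO
Why: Vanadium-catalysed hydroxyl-directed epoxidation of a homoallylic alcohol: the C7 alkoxide bound to the VO(acac)2-derived peroxide can deliver oxygen only to the C5=C6 face on which C7 sits, which is also the face anti to the first oxirane, so C5–O and C6–O form trans to the C1–C2 oxirane. Consuming the alkene at this point also removes the allylic activation of the C1–O bond before any ring-opening is attempted.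

Step 6
Reactants: 8 [(1S,2S,5S,6S)-1,2:5,6-diepoxycyclohexyl]methanol
Product: 9 (1S,2R,5S,6S)-2-benzyloxy-5,6-epoxy-1-(hydroxymethyl)cyclohexan-1-ol
Conditions: Ti(OiPr)4 (1.5 equiv), BnOH (5 equiv), toluene, 40–60 °C
Reagents that add atoms: benzyl alcohol, OCc1ccccc1
Why: Ti(OiPr)4-mediated opening of a 2,3-epoxy alcohol at the carbon remote from the carbinol: the C7 alkoxide and the C1–C2 oxirane oxygen chelate titanium and benzyl alcohol attacks C2 from the face opposite the oxirane, so C2–O forms with inversion, anti to C1–O, while the quaternary C1 cannot be attacked in the SN2 sense. The C5–C6 oxirane can be reached only through a looser six-membered chelate and is expected to react more slowly.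

Step 7
Reactants: 9 (1S,2R,5S,6S)-2-benzyloxy-5,6-epoxy-1-(hydroxymethyl)cyclohexan-1-ol
Product: 10 [(1S,2R,5S,6S)-2-benzyloxy-5,6-epoxy-1-hydroxycyclohexyl]methyl benzoate
Conditions: BzCl (1.1 equiv), pyridine, CH2Cl2, −20 → 0 °C
Reagents that add atoms: benzoyl chloride, O=C(Cl)c1ccccc1
Why: Acylation of the only acylable hydroxyl: the primary C7–OH is benzoylated, the tertiary C1–OH is inert under these conditions, and the oxirane is untouched at low temperature.

Step 8
Reactants: 10 [(1S,2R,5S,6S)-2-benzyloxy-5,6-epoxy-1-hydroxycyclohexyl]methyl benzoate; 11 benzoic acid
Product: 12 [(1R,2R,5R,6S)-5-benzoyloxy-2-benzyloxy-1,6-dihydroxycyclohexyl]methyl benzoate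
Conditions: PhCO2H (3 equiv), Cs2CO3 (0.5 equiv), DMF, rt; then 10, 80 °C
Reagents that add atoms: none
Why: Cs2CO3 turns one equivalent of 11 into cesium benzoate in the flask, and this carboxylate opens the cyclohexene oxide in the SN2 sense at C5 (epoxide ring-opening by a carboxylate), attacking from the face opposite the oxirane oxygen to give the trans-diaxial hydroxy ester, so C5–OBz is set by inversion and C6–OH keeps its configuration, while C6 is shielded by the adjacent quaternary C1 and deactivated by its oxygen. The remaining free acid protonates the C6 alkoxide as it forms, which suppresses acyl migration and oxirane migration through the C1 hydroxyl, and the C7 benzoate lies on the same face as the oxirane oxygen and cannot participate.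

Step 9
Reactants: 12 [(1R,2R,5R,6S)-5-benzoyloxy-2-benzyloxy-1,6-dihydroxycyclohexyl]methyl benzoate
Product: 13 [(1S,2R,5R,6S)-5-benzoyloxy-1,2,6-trihydroxycyclohexyl]methyl benzoate (target)
Conditions: H2 (1 atm), Pd/C (10 wt %), EtOAc, rt
Reagents that add atoms: none
Why: Hydrogenolysis of the benzyl ether over palladium on carbon in a neutral, non-nucleophilic solvent frees the C2 hydroxyl; the benzoates and the tertiary alcohol are inert, and the absence of acid or base avoids acyl migration.

## Compound list

1 | cyclohex-2-en-1-one | O=C1C=CCCC1 | starting material
2 | lithium cyclohexa-1,5-dien-1-olate | [Li+].[O-]C1=CCCC=C1 | intermediate (not isolated)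
3 | cyclohexa-1,5-dien-1-yl trifluoromethanesulfonate | O=S(=O)(OC1=CCCC=C1)C(F)(F)F | intermediate
4 | methyl cyclohexa-1,5-diene-1-carboxylate | COC(=O)C1=CCCC=C1 | intermediate
5 | (cyclohexa-1,5-dien-1-yl)methanol | OCC1=CCCC=C1 | intermediate
6 | diethyl L-(+)-tartrate, diethyl (2R,3R)-2,3-dihydroxybutanedioate | CCOC(=O)[C@H](O)[C@@H](O)C(=O)OCC | starting material (chiral ligand)
7 | [(1S,2S)-1,2-epoxycyclohex-5-en-1-yl]methanol, also [(1S,6S)-7-oxabicyclo[4.1.0]hept-2-en-1-yl]methanol | OC[C@]1(O2)[C@@H]2CCC=C1 | intermediate
8 | [(1S,2S,5S,6S)-1,2:5,6-diepoxycyclohexyl]methanol (route numbering) | OC[C@]1(O2)[C@@H]2CC[C@@H]3O[C@H]13 | intermediate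
9 | (1S,2R,5S,6S)-2-benzyloxy-5,6-epoxy-1-(hydroxymethyl)cyclohexan-1-ol (route numbering) | OC[C@]1(O)[C@H](OCc2ccccc2)CC[C@@H]2O[C@H]12 | intermediate
10 | [(1S,2R,5S,6S)-2-benzyloxy-5,6-epoxy-1-hydroxycyclohexyl]methyl benzoate (route numbering) | O=C(OC[C@]1(O)[C@H](OCc2ccccc2)CC[C@@H]2O[C@H]12)c1ccccc1 | intermediate
11 | benzoic acid | OC(=O)c1ccccc1 | starting material
12 | [(1R,2R,5R,6S)-5-benzoyloxy-2-benzyloxy-1,6-dihydroxycyclohexyl]methyl benzoate (route numbering) | O=C(OC[C@]1(O)[C@H](OCc2ccccc2)CC[C@@H](OC(=O)c2ccccc2)[C@@H]1O)c1ccccc1 | intermediate
13 | [(1S,2R,5R,6S)-5-benzoyloxy-1,2,6-trihydroxycyclohexyl]methyl benzoate (route numbering) | O=C(OC[C@]1(O)[C@H](O)CC[C@@H](OC(=O)c2ccccc2)[C@@H]1O)c1ccccc1 | target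

## Step count and least certain steps

Total step count: 9. Longest linear sequence: 9 steps (1 to 13); 6 and 11 are bought.

Step 4 (key step).
- What may go wrong: Lewis-acid-induced ring-opening or rearrangement of the tertiary allylic oxirane while it is still bound to the Ti(OiPr)4-derived catalyst, and oxidative aromatisation of the diene by the hydroperoxide. A smaller risk is erosion of enantioselectivity because the substituent on C1 is unsaturated.
- Fallback (resolution in place of asymmetric catalysis): from 5, hydroxyl-directed epoxidation without a chiral ligand (VO(acac)2 1 mol %, t-BuOOH, CH2Cl2, 0 °C) would give racemic (1,2-epoxycyclohex-5-en-1-yl)methanol F1. Lipase-catalysed acetylation (a lipase taken from a screening panel, vinyl acetate, t-BuOMe), a known way to resolve primary 2,3-epoxy alcohols, would then separate the antipodes. With an enzyme that acylates the (1R,2R) antipode to [(1R,2R)-1,2-epoxycyclohex-5-en-1-yl]methyl acetate F2, the alcohol left unreacted is 7, which rejoins the route at step 5.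

Step 5.
- What may go wrong: opening of the still allylic C1–C2 oxirane by the Lewis-acidic vanadium peroxide before the alkene is consumed. Incomplete face control is the lesser concern.
- Fallback (metal-free Prilezhaev epoxidation instead of delivery from a metal alkoxide): from 7, m-chloroperbenzoic acid in CH2Cl2 over solid NaHCO3 at 0 °C. The face is then set by hydrogen bonding of the peracid to C7–OH and by the preference of peracids to attack anti to an adjacent oxirane; both point to the face of C7. The product is 8 and no new compound is made.

Step 6.
- What may go wrong: loss of chemoselectivity between the two oxiranes at the temperature that an alcohol nucleophile needs (benzyl alcohol also opening C5–C6 once a titanium-bound diolate has formed), and transfer of isopropoxide instead of benzyloxide.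
- Fallback (carboxylate nucleophile and acyl shift in place of the benzyl ether): from 8, Ti(OiPr)4 (1.2 equiv) and 11 (1.1 equiv) in CH2Cl2 at rt would be used. This is the fastest and mildest of the titanium-mediated openings of 2,3-epoxy alcohols and has no competing alkoxide, so it should deliver benzoate to C2 and give (1S,2R,5S,6S)-5,6-epoxy-1-hydroxy-1-(hydroxymethyl)cyclohexan-2-yl benzoate F3. A catalytic amount of Et3N in CH2Cl2 would then move the acyl group from the secondary C2 oxygen to the cis primary C7 oxygen through the six-membered ortho-acid, giving [(1S,2R,5S,6S)-5,6-epoxy-1,2-dihydroxycyclohexyl]methyl benzoate F4. Opening of F4 at C5 under the conditions of step 8 would come back to the route at 13, so that neither the benzyl ether nor step 9 is needed.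

Step 8.
- What may go wrong: sluggish substitution at C5 at a temperature where other processes set in, namely attack at C6, benzoyl migration from C7 to the new C6 hydroxyl, or oxirane migration through the C1 alkoxide.
- Fallback (hydration followed by selective acylation): from 10, acid-catalysed hydration (HClO4 aq., THF, 0 °C) should open the oxirane at C5 with inversion, since C6 is deactivated by the neighbouring C1–O bond and the C7 ester cannot participate from the oxirane face. This gives [(1R,2R,5R,6S)-2-benzyloxy-1,5,6-trihydroxycyclohexyl]methyl benzoate F5. Benzoylation of the less hindered C5–OH (BzCl, 2,4,6-collidine, CH2Cl2, −40 °C) returns to the route at 12.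

## Further compounds

F1 | step 4 | racemic (1,2-epoxycyclohex-5-en-1-yl)methanol (cis-fused oxirane, both enantiomers) | OCC1(O2)C2CCC=C1
F2 | step 4 | [(1R,2R)-1,2-epoxycyclohex-5-en-1-yl]methyl acetate | CC(=O)OC[C@@]1(O2)[C@H]2CCC=C1
F0 | step 5 | none | none
F3 | step 6 | (1S,2R,5S,6S)-5,6-epoxy-1-hydroxy-1-(hydroxymethyl)cyclohexan-2-yl benzoate (route numbering) | OC[C@]1(O)[C@H](OC(=O)c2ccccc2)CC[C@@H]2O[C@H]12
F4 | step 6 | [(1S,2R,5S,6S)-5,6-epoxy-1,2-dihydroxycyclohexyl]methyl benzoate (route numbering) | O=C(OC[C@]1(O)[C@H](O)CC[C@@H]2O[C@H]12)c1ccccc1
F5 | step 8 | [(1R,2R,5R,6S)-2-benzyloxy-1,5,6-trihydroxycyclohexyl]methyl benzoate (route numbering) | O=C(OC[C@]1(O)[C@H](OCc2ccccc2)CC[C@@H](O)[C@@H]1O)c1ccccc1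
A1 | alternative 1 | 1,2,6-tris(benzyloxy)-5-(4-methoxybenzyloxy)cyclohex-3-ene-1-carboxylic acid (route numbering, carboxyl carbon = C7) | OC(=O)[C@]1(OCc2ccccc2)[C@H](OCc2ccccc2)C=C[C@@H](OCc2ccc(OC)cc2)[C@@H]1OCc1ccccc1
A2 | alternative 2 | 2,2-dimethyl-1,3-dioxan-5-one | CC1(C)OCC(=O)CO1
A3 | alternative 2 | acrolein (prop-2-enal) | C=CC=O
A4 | alternative 2 | 6-hydroxy-3,3-dimethyl-2,4-dioxabicyclo[3.3.1]nonan-9-one (hydroxyl syn to the ketone bridge) | O=C1[C@H]2CC[C@@H](O)[C@@H]1OC(C)(C)O2
A5 | alternative 3 | (2R)-2-benzoyloxy-5-oxohept-6-enal | C=CC(=O)CC[C@@H](OC(=O)c1ccccc1)C=O
A6 | alternative 3 | 4-benzoyloxy-3-hydroxy-2-methylidenecyclohexan-1-one (3,4-trans) | C=C1C(=O)CC[C@@H](OC(=O)c2ccccc2)[C@@H]1O
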